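**Retrosynthetic overview**

1. Numbering: ring C1 (CBr, CH3), C2 (CHBr), C3, C4 (CH carrying the side chain), C5, C6; side chain C8 (CBr, CH3) and C9 (CH2Br). The enabling feature is the vicinal trans-diaxial dibromide on ring carbons C1 and C2. It is the signature of a C1=C2 cyclohexene, so the only ring can be closed at C1–C2 by metathesis of an acyclic diene and brominated in the same flask under control of C4.
2. C8–Br is disconnected to a C8 tertiary alcohol next to C9–Br (last step, substitution with retention through a bromonium ion), because bromination of an isopropenyl group would not distinguish the faces at C8.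
3. The ring, C1–Br and C2–Br are disconnected to acyclic bromohydrin diene 11 (allyl terminus = C2, methallyl-type terminus = C1).
4. The C4/C8 pair comes from Sharpless epoxidation of (E)-allylic alcohol 4 and anti opening at C4 by a homomethallyl Grignard reagent; 4 comes from propargyl alcohol, Me3Al and allyl bromide.
5. Ring order: the cyclohexane is the only ring of the target and is formed in step 6; the oxiranes of 5 and 10 are temporary rings.

Key step: step 6

**Route**

Step 1
Reactants: 1 prop-2-yn-1-ol; 2 3-bromoprop-1-ene (allyl bromide)
Product: 4 (2E)-2-methylhexa-2,5-dien-1-ol, via alkenylalane 3 (not isolated)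
Conditions: Me3Al (3 equiv), Cp2ZrCl2 (0.25 equiv), CH2Cl2, 0 °C to rt; then 2 (2 equiv), Pd(PPh3)4 (3 mol%), THF, 0 °C to rt; aq. potassium sodium tartrate
Reagents that add atoms: trimethylaluminium, C[Al](C)C
Why: Negishi zirconium-catalysed syn-carboalumination places methyl on the internal and aluminium on the terminal alkyne carbon, and palladium-catalysed allylation of the alkenylalane proceeds with retention, so the trisubstituted alkene should form as the E isomer only.

Step 2
Reactants: 4 (2E)-2-methylhexa-2,5-dien-1-ol
Product: 5 [(2S,3S)-2-methyl-3-(prop-2-en-1-yl)oxiran-2-yl]methanol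
Conditions: Ti(OiPr)4 (10 mol%), L-(+)-diethyl tartrate (12 mol%), t-BuOOH (2 equiv), 4 Å MS, CH2Cl2, −20 °C
Reagents that add atoms: tert-butyl hydroperoxide, CC(C)(C)OO
Why: Sharpless asymmetric epoxidation with the L-(+)-tartrate ligand delivers oxygen to the face that gives the (2S,3S)-epoxide, as with other (E)-allylic alcohols, which sets C8 and the oxygen-bearing precursor of C4, while the isolated vinyl group is not an allylic alcohol and should stay untouched.

Step 3
Reactants: 5 [(2S,3S)-2-methyl-3-(prop-2-en-1-yl)oxiran-2-yl]methanol; 6 4-bromo-2-methylbut-1-ene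
Product: 8 (2R,3R)-2,6-dimethyl-3-(prop-2-en-1-yl)hept-6-ene-1,2-diol, via Grignard reagent 7 (not isolated)
Conditions: 6, Mg, THF, rt; then CuBr·SMe2 (10 mol%), 5 (3 equiv of 7 per 5), THF, −30 to 0 °C; sat. aq. NH4Cl
Reagents that add atoms: none
Why: Copper-catalysed Grignard opening of a 2-methyl-2,3-epoxy alcohol is an SN2 attack at the secondary epoxide carbon (the quaternary one is blocked) anti to oxygen, so C4 is set by inversion and the tertiary C8–O bond is not touched.

Step 4
Reactants: 8 (2R,3R)-2,6-dimethyl-3-(prop-2-en-1-yl)hept-6-ene-1,2-diol
Product: 10 (2R)-2-methyl-2-[(4R)-7-methylocta-1,7-dien-4-yl]oxirane, via primary tosylate 9 (not isolated)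
Conditions: NaH (2.5 equiv), 1-(p-toluenesulfonyl)imidazole (1.05 equiv), THF, 0 °C to rt
Reagents that add atoms: none
Why: One-pot Williamson-type epoxide formation, in which the primary alkoxide is sulfonylated selectively and the tertiary alkoxide displaces the tosylate (3-exo-tet), so no bond to C8 is broken and its configuration is kept.

Step 5
Reactants: 10 (2R)-2-methyl-2-[(4R)-7-methylocta-1,7-dien-4-yl]oxirane
Product: 11 (2R,3R)-1-bromo-2,6-dimethyl-3-(prop-2-en-1-yl)hept-6-en-2-ol
Conditions: LiBr (2 equiv), AcOH (3 equiv), THF, rt
Reagents that add atoms: lithium bromide, [Li+].[Br-]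
Why: Buffered halide opening of a terminal epoxide is an SN2 attack of bromide at the unhindered CH2 (C9), which installs the primary bromide, frees the C8 tertiary alcohol with its configuration intact and is mild enough to spare both alkenes.

Step 6
Reactants: 11 (2R,3R)-1-bromo-2,6-dimethyl-3-(prop-2-en-1-yl)hept-6-en-2-ol
Product: 13 (2R)-1-bromo-2-[(1R,3S,4S)-3,4-dibromo-4-methylcyclohexyl]propan-2-ol, via cyclohexene bromohydrin 12 (not isolated)
Conditions: second-generation Grubbs catalyst (H2IMes)(PCy3)Cl2Ru=CHPh (3 mol%), CH2Cl2 (0.01 M), 40 °C, Ar sparge; then −78 °C, Br2 (1.1 equiv) in CH2Cl2; aq. Na2S2O3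
Reagents that add atoms: bromine, BrBr
Why: The ruthenium benzylidene initiates at the monosubstituted allyl terminus, the resulting alkylidene adds [2+2] to the 1,1-disubstituted terminus, and cycloreversion of the ruthenacyclobutane releases ethene and the trisubstituted C1=C2 alkene of 12; bromine added to the same flask then forms a bromonium ion that bromide opens anti. The closest known reaction types are ring-closing metathesis of 2-methylocta-1,7-dienes to 1-methylcyclohexenes and the bromination of 4-substituted 1-methylcyclohexenes such as alpha-terpineol to their trans-diaxial dibromides. The six-membered carbocycle is closed by ring-closing olefin metathesis, the two alkene carbons that shed their CH2 groups becoming C1 and C2. C1 and C2 are set under control of C4: with the side chain equatorial, diaxial (Fürst–Plattner) opening of either bromonium face converges on the same trans-diaxial dibromide, with bromine at C1 cis and bromine at C2 trans to the side chain, which is the (1S,2S) arrangement. The step needs the carbene to ignore the alkyl bromide and the tertiary alcohol, which second-generation ruthenium catalysts do, and it needs bromide to outrun the C8 hydroxyl at the bromonium ion, which the low temperature, the non-polar solvent and the boat conformation required for a cineole-type ether closure should secure. Only one ring size can arise because the substrate holds exactly two alkenes.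

Step 7
Reactants: 13 (2R)-1-bromo-2-[(1R,3S,4S)-3,4-dibromo-4-methylcyclohexyl]propan-2-ol
Product: 14 (1S,2S,4R)-1,2-dibromo-4-[(2R)-1,2-dibromopropan-2-yl]-1-methylcyclohexane
Conditions: HBr (33 wt% in AcOH, 5 equiv), CH2Cl2, 0 °C
Reagents that add atoms: hydrogen bromide, Br
Why: Acid-promoted substitution with neighbouring-group participation (the classical bromohydrin to vicinal dibromide conversion): the C9 bromine displaces the protonated hydroxyl from the rear to give a bromonium ion, and bromide opens it at the tertiary carbon anti to the bridging bromine, so two inversions should return bromine to the site the hydroxyl held and C8 stays (R), while the ring dibromide is inert at 0 °C.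

**Compound list**

1 | prop-2-yn-1-ol | C#CCO | starting material
2 | 3-bromoprop-1-ene (allyl bromide) | C=CCBr | starting material
3 | [(1E)-3-(dimethylalumanyloxy)-2-methylprop-1-en-1-yl]dimethylalumane | C[Al](C)/C=C(\C)CO[Al](C)C | intermediate
4 | (2E)-2-methylhexa-2,5-dien-1-ol | C=CC/C=C(\C)CO | intermediate
5 | [(2S,3S)-2-methyl-3-(prop-2-en-1-yl)oxiran-2-yl]methanol | OC[C@]1(C)O[C@H]1CC=C | intermediate
6 | 4-bromo-2-methylbut-1-ene | C=C(C)CCBr | starting material
7 | (3-methylbut-3-en-1-yl)magnesium bromide | C=C(C)CC[Mg]Br | intermediate
8 | (2R,3R)-2,6-dimethyl-3-(prop-2-en-1-yl)hept-6-ene-1,2-diol | OC[C@](C)(O)[C@@H](CC=C)CCC(C)=C | intermediate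
9 | (2R,3R)-2-hydroxy-2,6-dimethyl-3-(prop-2-en-1-yl)hept-6-en-1-yl 4-methylbenzenesulfonate | Cc1ccc(cc1)S(=O)(=O)OC[C@](C)(O)[C@@H](CC=C)CCC(C)=C | intermediate
10 | (2R)-2-methyl-2-[(4R)-7-methylocta-1,7-dien-4-yl]oxirane | C1[C@](C)(O1)[C@@H](CC=C)CCC(C)=C | intermediate
11 | (2R,3R)-1-bromo-2,6-dimethyl-3-(prop-2-en-1-yl)hept-6-en-2-ol | BrC[C@](C)(O)[C@@H](CC=C)CCC(C)=C | intermediate
12 | (2R)-1-bromo-2-[(1R)-4-methylcyclohex-3-en-1-yl]propan-2-ol | BrC[C@](C)(O)[C@@H]1CCC(C)=CC1 | intermediate
13 | (2R)-1-bromo-2-[(1R,3S,4S)-3,4-dibromo-4-methylcyclohexyl]propan-2-ol | BrC[C@](C)(O)[C@@H]1CC[C@](C)(Br)[C@@H](Br)C1 | intermediate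
14 | (1S,2S,4R)-1,2-dibromo-4-[(2R)-1,2-dibromopropan-2-yl]-1-methylcyclohexane | C[C@](Br)(CBr)[C@@H]1CC[C@](C)(Br)[C@@H](Br)C1 | target

**Step count and risks**

Total step count: 7. Longest linear sequence: 7 steps (1 to 14).

Steps most likely to fail:

Step 7. The tertiary carbinol may ionise without bromine bridging, or the cation may eliminate and take up HBr again; either process would erode the configuration at C8 or leave alkene by-products. The fallback sets out from 13. Acylation with trifluoroacetic anhydride and pyridine in CH2Cl2 at 0 °C should give (2R)-1-bromo-2-[(1R,3S,4S)-3,4-dibromo-4-methylcyclohexyl]propan-2-yl trifluoroacetate F1. This ester is ionised with MgBr2·OEt2 in CH2Cl2 at −40 °C in the absence of protic acid, so that anchimerically assisted departure of trifluoroacetate and bromide capture occur without a path for elimination and re-addition. The route is rejoined at 14.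

Step 6. The bromonium ion may be intercepted by the free C8 hydroxyl (bromo-etherification to a bridged ether), or ruthenium hydride species may shift the allyl double bond before closure. The fallback sets out from 10 and keeps the oxygen masked during bromination. Ring-closing metathesis of 10 with the same catalyst should give (2R)-2-methyl-2-[(1R)-4-methylcyclohex-3-en-1-yl]oxirane F2. Bromination with pyridinium tribromide in CH2Cl2 at −40 °C over solid K2CO3 should give (2R)-2-[(1R,3S,4S)-3,4-dibromo-4-methylcyclohexyl]-2-methyloxirane F3. Opening of the oxirane at CH2 with LiBr and AcOH in THF rejoins the route at 13.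

Step 1. During the palladium-catalysed allylation, methyl instead of alkenyl may transfer from aluminium, or the alkenylalane carrying the aluminium alkoxide may be protonated, leading to low conversion. The fallback sets out from 1. The same carboalumination is quenched with iodine to give (2E)-3-iodo-2-methylprop-2-en-1-ol F4, which is isolated and joined to allyltributylstannane by Stille coupling (Pd2(dba)3, AsPh3, DMF, rt). The route is rejoined at 4.

**Further compounds**

F1 | step 7 | (2R)-1-bromo-2-[(1R,3S,4S)-3,4-dibromo-4-methylcyclohexyl]propan-2-yl trifluoroacetate | BrC[C@](C)(OC(=O)C(F)(F)F)[C@@H]1CC[C@](C)(Br)[C@@H](Br)C1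
F2 | step 6 | (2R)-2-methyl-2-[(1R)-4-methylcyclohex-3-en-1-yl]oxirane | C1[C@](C)(O1)[C@@H]2CCC(C)=CC2
F3 | step 6 | (2R)-2-[(1R,3S,4S)-3,4-dibromo-4-methylcyclohexyl]-2-methyloxirane | C1[C@](C)(O1)[C@@H]2CC[C@](C)(Br)[C@@H](Br)C2
F4 | step 1 | (2E)-3-iodo-2-methylprop-2-en-1-ol | OC/C(C)=C/I
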